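**Retrosynthetic overview**
1. The last disconnection is the depside ester between the ring A carbonyl carbon and the oxygen on C3' of ring B. The partners are a C4-silylated ring A acid and a ring B phenol with benzylated C2'/C4' hydroxyls and carboxyl, so fluoride and then neutral hydrogenolysis end the route.
2. The plan rests on ring A, a 5-propylresorcinol nucleus whose two oxygens are unlike (methyl ether on C2, free hydroxyl on C4). A vinylketene benzannulation delivers the C2 oxygen as a free phenol and the C4 oxygen as a silyl ether in the ring-forming event itself.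
3. Ring A is cut at C2–C3, C4–C5 and C1–C2 into 3-propylcyclobut-2-en-1-one and (triisopropylsilyloxy)ethyne. The carboxyl carbon is added afterwards at C1 by phenoxide-directed formylation.
4. The siloxyalkyne is made from trimethylsilylacetylene (acetylide oxygenation, O-silylation, C-desilylation), because the unsubstituted ethynolate is hard to generate and leaves its carbon open to silylation.
5. Ring order: the four-membered ring first (dichloroketene plus pent-1-yne), then ring A. Ring B is bought as 2,4-dihydroxy-6-propylbenzoic acid and gains its C3' oxygen by ortho-formylation and Baeyer–Villiger oxidation.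

Key step: step 5

Remark: ring A is numbered from the carbonyl-bearing carbon (C1) through C2 (OMe) and C4 (OH) to C6 (propyl), and ring B from C1' (CO2H) to C6' (propyl); 2,4-dihydroxy-6-propylbenzoic acid is assumed to be a catalogue compound.

**Step 1**
Reactants: 1 pent-1-yne; 2 trichloroacetyl chloride
Product: 4 4,4-dichloro-3-propylcyclobut-2-en-1-one, via dichloroketene 3 (not isolated)
Conditions: Zn–Cu couple, Et2O–DME, slow addition of 2, rt
Reagents that add atoms: none
Why: Zinc strips two chlorines from 2 to give dichloroketene, and in the ketene–alkyne [2+2] cycloaddition the nucleophilic terminal carbon of 1 bonds to the ketene carbonyl carbon, which places propyl at C3 beside the CCl2 carbon.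

**Step 2**
Reactants: 4 4,4-dichloro-3-propylcyclobut-2-en-1-one
Product: 5 3-propylcyclobut-2-en-1-one
Conditions: Zn dust, AcOH, TMEDA, EtOH, 0 °C to rt
Reagents that add atoms: none
Why: Both C–Cl bonds lie alpha to the carbonyl and are removed through zinc enolates (reductive dehalogenation of an alpha-halo ketone), and the AcOH–TMEDA buffer protonates at carbon without shifting or reducing the ring double bond.

**Step 3**
Reactants: 6 ethynyl(trimethyl)silane; 7 triisopropylsilyl trifluoromethanesulfonate
Product: 10 1-(triisopropylsilyloxy)-2-(trimethylsilyl)ethyne, via lithium (trimethylsilyl)acetylide 8 (not isolated), via lithium 2-(trimethylsilyl)ethynolate 9 (not isolated)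
Conditions: n-BuLi, THF, −78 °C; LiOOt-Bu (from anhydrous t-BuOOH and LiN(SiMe3)2), −78 to 0 °C; then 7, −78 to 0 °C
Reagents that add atoms: tert-butyl hydroperoxide, CC(C)(C)OO
Why: The acetylide attacks the electrophilic peroxide oxygen (oxygenation of a lithium acetylide to an ynolate), and the bulky silyl triflate then reacts at oxygen because the ynolate carbon is shielded by SiMe3.

**Step 4**
Reactants: 10 1-(triisopropylsilyloxy)-2-(trimethylsilyl)ethyne
Product: 11 (triisopropylsilyloxy)ethyne
Conditions: K2CO3 (cat.), MeOH–THF, 0 °C; careful concentration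
Reagents that add atoms: none
Why: Methoxide-catalysed protiodesilylation of an alkynyl–SiMe3 bond should be far faster than attack at the hindered oxygen-bound triisopropylsilyl group, and the electron-rich ynol ether is inert to base, so only the C–Si bond should break.

**Step 5**
Reactants: 5 3-propylcyclobut-2-en-1-one; 11 (triisopropylsilyloxy)ethyne
Product: 16 3-propyl-5-(triisopropylsilyloxy)phenol, via vinylketene 12 (not isolated), via 4-vinylcyclobutenone 13 (not isolated), via dienylketene 14 (not isolated), via cyclohexadienone 15 (not isolated)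
Conditions: toluene, argon, 80 °C, then 110 °C
Reagents that add atoms: none
Why: Heat opens 5 in a 4π electrocyclic reaction (its C(=O)–CH2 bond breaks) to vinylketene 12, and the ketene C=C of 12 takes up 11 in a [2+2] cycloaddition that closes the transient four-membered ring of 13 and forms the ring A bonds C2–C3 and C4–C5. A second 4π opening turns 13 into dienylketene 14, and a thermal disrotatory 6π electrocyclisation between the ketene carbon and the terminal CH2 closes the six-membered ring A, re-forming C1–C2, after which dienone 15 tautomerises to phenol 16. The closest known reaction type is the Danheiser benzannulation of 3-alkylcyclobutenones with alkoxy- and trialkylsiloxyalkynes. The one selectivity required is the orientation of the [2+2] step, and it is secured by the oxygen lone pair of 11, which makes the CH carbon the nucleophilic terminus that bonds to the electrophilic ketene carbonyl carbon; OTIPS therefore ends up meta to the new hydroxyl and propyl meta to both. The ketene oxygen emerges as the free C2 hydroxyl and the alkyne oxygen as the C4 silyl ether, and no stereocentre remains because the only sp3 centre formed (C4 of racemic 13) is destroyed on ring opening. A slight excess of 11 should keep product 16 from competing as a trap for 12.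

**Step 6**
Reactants: 16 3-propyl-5-(triisopropylsilyloxy)phenol
Product: 18 2-hydroxy-6-propyl-4-(triisopropylsilyloxy)benzaldehyde, via salicyl alcohol 17 (not isolated)
Conditions: MgCl2 (anhydrous), Et3N, (CH2O)n, THF, reflux; 1 M HCl work-up
Reagents that add atoms: paraformaldehyde (reacts as formaldehyde), C=O
Why: In the Casnati–Skattebøl ortho-formylation the magnesium-bound phenoxide delivers formaldehyde only to an ortho carbon, where C1 (next to n-propyl, para to OTIPS) is open while C3 is screened by the neighbouring triisopropylsilyl ether, and a second formaldehyde oxidises the magnesium alkoxide of 17 to the aldehyde by hydride transfer.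

**Step 7**
Reactants: 18 2-hydroxy-6-propyl-4-(triisopropylsilyloxy)benzaldehyde
Product: 19 2-methoxy-6-propyl-4-(triisopropylsilyloxy)benzaldehyde
Conditions: MeOH, PPh3, DIAD, THF, 0 °C to rt
Reagents that add atoms: methanol, CO
Why: The acidic salicylaldehyde hydroxyl is a good pronucleophile for a Mitsunobu etherification, whose neutral medium spares the aryl silyl ether that the para formyl group makes sensitive to carbonate bases.

**Step 8**
Reactants: 19 2-methoxy-6-propyl-4-(triisopropylsilyloxy)benzaldehyde
Product: 20 2-methoxy-6-propyl-4-(triisopropylsilyloxy)benzoic acid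
Conditions: NaClO2, NaH2PO4, 2-methylbut-2-ene, t-BuOH–H2O, rt
Reagents that add atoms: sodium chlorite, [Na+].[O-]Cl=O
Why: The Pinnick oxidation converts hindered electron-rich benzaldehydes into acids at mildly acidic pH, the alkene scavenger prevents ring chlorination, and the silyl ether tolerates the buffer.

**Step 9**
Reactants: 21 2,4-dihydroxy-6-propylbenzoic acid
Product: 22 benzyl 4-(benzyloxy)-2-hydroxy-6-propylbenzoate
Conditions: BnBr (2 equiv), K2CO3, DMF, rt
Reagents that add atoms: benzyl bromide, BrCc1ccccc1
Why: In this Williamson-type alkylation the carboxylate and the C4' phenoxide are benzylated, while the C2' hydroxyl stays free because it is held in a hydrogen bond to the ester carbonyl and only two equivalents of halide are offered.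

**Step 10**
Reactants: 22 benzyl 4-(benzyloxy)-2-hydroxy-6-propylbenzoate
Product: 24 benzyl 4-(benzyloxy)-3-formyl-2-hydroxy-6-propylbenzoate, via hydroxymethyl phenol 23 (not isolated)
Conditions: MgCl2 (anhydrous), Et3N, (CH2O)n, MeCN, reflux; 1 M HCl work-up
Reagents that add atoms: paraformaldehyde (reacts as formaldehyde), C=O
Why: The Casnati–Skattebøl formylation strikes only ortho to a free phenol, and the single free hydroxyl (C2') has one open ortho carbon, C3', which the C4' ether and the para propyl group also activate, so the substrate fixes the regiochemistry.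

**Step 11**
Reactants: 24 benzyl 4-(benzyloxy)-3-formyl-2-hydroxy-6-propylbenzoate
Product: 25 benzyl 2,4-bis(benzyloxy)-3-formyl-6-propylbenzoate
Conditions: BnBr, K2CO3, DMF, 60 °C
Reagents that add atoms: benzyl bromide, BrCc1ccccc1
Why: This Williamson etherification of the last phenol needs warming because the hydroxyl is hydrogen-bonded between two carbonyl groups, and the aldehyde and the hindered benzyl ester are inert to carbonate.

**Step 12**
Reactants: 25 benzyl 2,4-bis(benzyloxy)-3-formyl-6-propylbenzoate
Product: 27 benzyl 2,4-bis(benzyloxy)-3-hydroxy-6-propylbenzoate, via aryl formate 26 (not isolated)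
Conditions: mCPBA, CH2Cl2, 0 °C to rt; then Et3N, MeOH, rt
Reagents that add atoms: 3-chloroperbenzoic acid, OOC(=O)c1cccc(Cl)c1
Why: Baeyer–Villiger oxidation of a benzaldehyde flanked by two alkoxy groups proceeds with aryl migration to formate 26, which mild methanolysis cleaves while the di-ortho-substituted benzyl ester stays intact.

**Step 13**
Reactants: 20 2-methoxy-6-propyl-4-(triisopropylsilyloxy)benzoic acid; 27 benzyl 2,4-bis(benzyloxy)-3-hydroxy-6-propylbenzoate
Product: 29 benzyl 2,4-bis(benzyloxy)-3-{[2-methoxy-6-propyl-4-(triisopropylsilyloxy)benzoyl]oxy}-6-propylbenzoate, via mixed trifluoroacetic anhydride 28 (not isolated)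
Conditions: (CF3CO)2O, toluene, 0 °C to rt
Reagents that add atoms: none
Why: In this mixed-anhydride esterification, customary for depsides, 28 ionises towards an acylium ion stabilised by the ortho methoxy and para silyloxy groups, a linear electrophile that escapes the hindrance of the 2,6-disubstituted acid and is captured by the only free hydroxyl of 27.

**Step 14**
Reactants: 29 benzyl 2,4-bis(benzyloxy)-3-{[2-methoxy-6-propyl-4-(triisopropylsilyloxy)benzoyl]oxy}-6-propylbenzoate
Product: 30 benzyl 2,4-bis(benzyloxy)-3-[(4-hydroxy-2-methoxy-6-propylbenzoyl)oxy]-6-propylbenzoate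
Conditions: Bu4NF, AcOH (1:1), THF, 0 °C
Reagents that add atoms: none
Why: Fluoride cleaves the aryl silyl ether, the acetic acid buffer protonates the phenoxide at once so that the aryl ester is not attacked, and the benzyl groups are inert.

**Step 15**
Reactants: 30 benzyl 2,4-bis(benzyloxy)-3-[(4-hydroxy-2-methoxy-6-propylbenzoyl)oxy]-6-propylbenzoate
Product: 31 2,4-dihydroxy-3-[(4-hydroxy-2-methoxy-6-propylbenzoyl)oxy]-6-propylbenzoic acid (target)
Conditions: H2 (1 atm), 10% Pd/C, EtOAc, rt
Reagents that add atoms: none
Why: Catalytic hydrogenolysis removes both benzyl ethers and the benzyl ester under neutral conditions, so the acyl group should not migrate from the C3' oxygen to the freed C2' or C4' hydroxyls, and the aryl ester and methyl ether remain.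

**Compound list**
1 | pent-1-yne | CCCC#C | starting material
2 | trichloroacetyl chloride | O=C(Cl)C(Cl)(Cl)Cl | starting material
3 | dichloroketene | O=C=C(Cl)Cl | intermediate
4 | 4,4-dichloro-3-propylcyclobut-2-en-1-one | CCCC1=CC(=O)C1(Cl)Cl | intermediate
5 | 3-propylcyclobut-2-en-1-one | CCCC1=CC(=O)C1 | intermediate
6 | ethynyl(trimethyl)silane | C#C[Si](C)(C)C | starting material
7 | triisopropylsilyl trifluoromethanesulfonate | CC(C)[Si](OS(=O)(=O)C(F)(F)F)(C(C)C)C(C)C | starting material
8 | lithium (trimethylsilyl)acetylide | [Li+].[C-]#C[Si](C)(C)C | intermediate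
9 | lithium 2-(trimethylsilyl)ethynolate | [Li+].[O-]C#C[Si](C)(C)C | intermediate
10 | 1-(triisopropylsilyloxy)-2-(trimethylsilyl)ethyne | C[Si](C)(C)C#CO[Si](C(C)C)(C(C)C)C(C)C | intermediate
11 | (triisopropylsilyloxy)ethyne | C#CO[Si](C(C)C)(C(C)C)C(C)C | intermediate
12 | 3-methylidenehex-1-en-1-one (vinylketene) | CCCC(=C)C=C=O | intermediate
13 | 4-(pent-1-en-2-yl)-3-(triisopropylsilyloxy)cyclobut-2-en-1-one (racemic) | CCCC(=C)C1C(=O)C=C1O[Si](C(C)C)(C(C)C)C(C)C | intermediate
14 | (3E)-5-methylidene-3-(triisopropylsilyloxy)octa-1,3-dien-1-one (dienylketene) | O=C=C/C(O[Si](C(C)C)(C(C)C)C(C)C)=C\C(=C)CCC | intermediate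
15 | 5-propyl-3-(triisopropylsilyloxy)cyclohexa-2,4-dien-1-one | CCCC1=CC(O[Si](C(C)C)(C(C)C)C(C)C)=CC(=O)C1 | intermediate
16 | 3-propyl-5-(triisopropylsilyloxy)phenol | CCCc1cc(O)cc(O[Si](C(C)C)(C(C)C)C(C)C)c1 | intermediate
17 | 2-(hydroxymethyl)-3-propyl-5-(triisopropylsilyloxy)phenol (present as its magnesium salt) | CCCc1cc(O[Si](C(C)C)(C(C)C)C(C)C)cc(O)c1CO | intermediate
18 | 2-hydroxy-6-propyl-4-(triisopropylsilyloxy)benzaldehyde | CCCc1cc(O[Si](C(C)C)(C(C)C)C(C)C)cc(O)c1C=O | intermediate
19 | 2-methoxy-6-propyl-4-(triisopropylsilyloxy)benzaldehyde | CCCc1cc(O[Si](C(C)C)(C(C)C)C(C)C)cc(OC)c1C=O | intermediate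
20 | 2-methoxy-6-propyl-4-(triisopropylsilyloxy)benzoic acid | CCCc1cc(O[Si](C(C)C)(C(C)C)C(C)C)cc(OC)c1C(=O)O | intermediate
21 | 2,4-dihydroxy-6-propylbenzoic acid | CCCc1cc(O)cc(O)c1C(=O)O | starting material
22 | benzyl 4-(benzyloxy)-2-hydroxy-6-propylbenzoate | CCCc1cc(OCc2ccccc2)cc(O)c1C(=O)OCc1ccccc1 | intermediate
23 | benzyl 4-(benzyloxy)-2-hydroxy-3-(hydroxymethyl)-6-propylbenzoate (present as its magnesium salt) | CCCc1cc(OCc2ccccc2)c(CO)c(O)c1C(=O)OCc1ccccc1 | intermediate
24 | benzyl 4-(benzyloxy)-3-formyl-2-hydroxy-6-propylbenzoate | CCCc1cc(OCc2ccccc2)c(C=O)c(O)c1C(=O)OCc1ccccc1 | intermediate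
25 | benzyl 2,4-bis(benzyloxy)-3-formyl-6-propylbenzoate | CCCc1cc(OCc2ccccc2)c(C=O)c(OCc2ccccc2)c1C(=O)OCc1ccccc1 | intermediate
26 | benzyl 2,4-bis(benzyloxy)-3-(formyloxy)-6-propylbenzoate | CCCc1cc(OCc2ccccc2)c(OC=O)c(OCc2ccccc2)c1C(=O)OCc1ccccc1 | intermediate
27 | benzyl 2,4-bis(benzyloxy)-3-hydroxy-6-propylbenzoate | CCCc1cc(OCc2ccccc2)c(O)c(OCc2ccccc2)c1C(=O)OCc1ccccc1 | intermediate
28 | 2-methoxy-6-propyl-4-(triisopropylsilyloxy)benzoic trifluoroacetic anhydride | CCCc1cc(O[Si](C(C)C)(C(C)C)C(C)C)cc(OC)c1C(=O)OC(=O)C(F)(F)F | intermediate
29 | benzyl 2,4-bis(benzyloxy)-3-{[2-methoxy-6-propyl-4-(triisopropylsilyloxy)benzoyl]oxy}-6-propylbenzoate | CCCc1cc(O[Si](C(C)C)(C(C)C)C(C)C)cc(OC)c1C(=O)Oc1c(OCc2ccccc2)cc(CCC)c(C(=O)OCc2ccccc2)c1OCc1ccccc1 | intermediate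
30 | benzyl 2,4-bis(benzyloxy)-3-[(4-hydroxy-2-methoxy-6-propylbenzoyl)oxy]-6-propylbenzoate | CCCc1cc(O)cc(OC)c1C(=O)Oc1c(OCc2ccccc2)cc(CCC)c(C(=O)OCc2ccccc2)c1OCc1ccccc1 | intermediate
31 | 2,4-dihydroxy-3-[(4-hydroxy-2-methoxy-6-propylbenzoyl)oxy]-6-propylbenzoic acid | CCCc1cc(O)cc(OC)c1C(=O)Oc1c(O)cc(CCC)c(C(=O)O)c1O | target

**Total step count:** 15
**Longest linear sequence:** 9 steps (1, 2, 5, 6, 7, 8, 13, 14, 15). The branch through steps 3 and 4 is equally long, and the ring B branch contributes 7.

**Three steps most likely to fail**

**Risk at step 4.** Methoxide may also attack the oxygen-bound silicon, which would release the ynolate and destroy the ynol ether, and the low-boiling product may be lost on concentration. The fallback drops the unmasking and sets out from 10, together with 5.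
- The two are heated in toluene as in the key step. Here 10 is an internal siloxyalkyne, the class on which this benzannulation is best established.
- Its SiMe3-bearing carbon is the nucleophilic end, because the developing cation sits on the oxygen-bearing carbon, beta to silicon, and it bonds to the ketene carbonyl carbon.
- The product should be 5-propyl-3-(triisopropylsilyloxy)-2-(trimethylsilyl)phenol F1.
- Ipso-protodesilylation with CF3CO2H in CH2Cl2 at 0 °C then removes the aryl SiMe3 group. This group sits on the most nucleophilic ring carbon (ortho to both oxygens, para to propyl), and the aryl triisopropylsilyl ether is kept.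
- The fallback comes back to the route at 16.

**Risk at step 5.** At the temperature needed to open 5, three things may compete with capture of 12: an oxygen-to-carbon silyl shift of the unhindered terminal siloxyalkyne to a silylketene, self-condensation of 5, and acylation of the product phenol by the ketene. The fallback sets out from 11 and makes the same vinylketene at room temperature by a photochemical Wolff rearrangement, the diazo ketone variant of the benzannulation.
- Hexan-2-one F2 (bought) is methylenated at its more substituted alpha carbon (paraformaldehyde, diisopropylammonium trifluoroacetate, THF, reflux) to 3-methylidenehexan-2-one F3.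
- Kinetic enolisation at the methyl group (LiN(SiMe3)2, THF, −78 °C) and acylation with 2,2,2-trifluoroethyl trifluoroacetate give 1,1,1-trifluoro-5-methylideneoctane-2,4-dione F4.
- Detrifluoroacetylative diazo transfer (methanesulfonyl azide, Et3N, H2O, MeCN) gives 1-diazo-3-methylidenehexan-2-one F5.
- Irradiation of F5 with 11 in CH2Cl2 at rt expels nitrogen. The fallback comes back to the route at 12, which is trapped as 13 before any heating.
- A short period in hot toluene then carries 13 through 14 and 15 to 16.

**Risk at step 6.** The formylation may divide between the two ortho carbons C1 and C3 if the silyl ether screens C3 less than expected, and the silyl group may be lost slowly on long heating. The fallback sets out from 16 and restores the differentiation of the oxygens by chelation instead of by bulk.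
- Bu4NF in THF gives symmetric 5-propylbenzene-1,3-diol F6, in which the two carbons flanked by hydroxyl and propyl are equivalent.
- Vilsmeier–Haack formylation (POCl3, DMF) gives 2,4-dihydroxy-6-propylbenzaldehyde F7.
- Triisopropylsilyl chloride with imidazole in CH2Cl2 at 0 °C silylates only the C4 hydroxyl, because the C2 hydroxyl is locked in a hydrogen bond to the aldehyde.
- The fallback comes back to the route at 18.

**Further compounds**
F1 | step 4 | 5-propyl-3-(triisopropylsilyloxy)-2-(trimethylsilyl)phenol | CCCc1cc(O)c([Si](C)(C)C)c(O[Si](C(C)C)(C(C)C)C(C)C)c1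
F2 | step 5 | hexan-2-one (bought) | CCCCC(C)=O
F3 | step 5 | 3-methylidenehexan-2-one | CCCC(=C)C(C)=O
F4 | step 5 | 1,1,1-trifluoro-5-methylideneoctane-2,4-dione | CCCC(=C)C(=O)CC(=O)C(F)(F)F
F5 | step 5 | 1-diazo-3-methylidenehexan-2-one | CCCC(=C)C(=O)C=[N+]=[N-]
F6 | step 6 | 5-propylbenzene-1,3-diol | CCCc1cc(O)cc(O)c1
F7 | step 6 | 2,4-dihydroxy-6-propylbenzaldehyde | CCCc1cc(O)cc(O)c1C=O
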